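**Retrosynthetic overview**
1. Target 21 ← desilylation of 20 ← titanium-induced 1,22-reductive elimination of the C6/C6' bis-tertiary diol 19. This one step moves the whole π-system into the retro pattern and creates both exocyclic alkenes.
2. 19 ← Red-Al reduction of bis-propargylic diol 18 ← two successive acetylide additions of the C22 heptaene-diyne 14 to ring ketones 8 and 6.
3. 14 ← twofold Wittig of C10 dialdehyde 11 with the C6 enynyl phosphonium salt 10 (from enynol 9).
4. Left ketone 8 ← (S)-phorenol 7 ← CBS reduction of ketoisophorone 1. Right ketone 6 ← trans-diol 5 ← directed reduction of hydroxy-dione 4 ← selenide opening ← organocatalytic asymmetric epoxidation of 1.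
5. Ring order: both six-membered rings are bought intact in 1 and are never rebuilt. The only ring formed is the oxirane of 2 (step 1), opened again in step 2.

Assumption: the named catalyst antipodes are taken to give the stated faces (usual CBS enone model; amine chosen from the epi-quinine/epi-quinidine pair) and are checked on 7 and 2; the carbinol configurations at C6 and C6' in 16–19 are left undefined because step 12 destroys both centres.

Locants C1–C15 and C1'–C15' are the carotenoid locants of the target (unprimed = ring with the 4,5-double bond). TBS = tert-butyldimethylsilyl.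

**Step 1**
Reactants: 1 ketoisophorone (2,6,6-trimethylcyclohex-2-ene-1,4-dione)
Product: 2 (2S,3R)-2,3-epoxy-2,6,6-trimethylcyclohexane-1,4-dione
Conditions: 9-amino(9-deoxy)epi-quinine (10 mol %), TFA (20 mol %), 30% aq. H2O2 (1.5 equiv), dioxane, 30 °C
Reagents that add atoms: hydrogen peroxide OO
Why: Proposed new method: the primary amine condenses only with the unhindered C4 carbonyl (C1 lies between two fully substituted carbons), H2O2 adds to the iminium at C2 and the enamine closes the oxirane at C3 (Weitz–Scheffer-type epoxidation under iminium/enamine catalysis) on one enantiotopic face, so C2 (the future C5') and C3 are set together; the closest known reaction type is the amine-salt-catalysed asymmetric epoxidation of simple 3-substituted cyclohex-2-enones, which has not been shown on a cyclic 2-ene-1,4-dione.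

**Step 2**
Reactants: 2 (2S,3R)-2,3-epoxy-2,6,6-trimethylcyclohexane-1,4-dione
Product: 4 (2S)-2-hydroxy-2,6,6-trimethylcyclohexane-1,4-dione, via 3-phenylselanyl ketone 3 (not isolated)
Conditions: (PhSe)2 (1.2 equiv), NaBH4 (2.4 equiv), EtOH, then AcOH, 0 °C → rt
Reagents that add atoms: none
Why: Organoselenium reductive opening of an α,β-epoxy ketone: PhSe− opens the oxirane by SN2 at the secondary C3 (α to the C4 ketone; C2 is tertiary and hindered), a second selenolate removes selenium from 3 and the enol ketonises, so only the C3–O bond breaks and the C2 carbinol keeps its configuration.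

**Step 3**
Reactants: 4 (2S)-2-hydroxy-2,6,6-trimethylcyclohexane-1,4-dione
Product: 5 (2S,4R)-2,4-dihydroxy-2,6,6-trimethylcyclohexan-1-one
Conditions: Me4NBH(OAc)3 (4 equiv), MeCN/AcOH 1:1, −25 °C
Reagents that add atoms: none
Why: Evans–Saksena directed reduction: the tertiary 2-OH exchanges onto boron and delivers hydride to the β-carbonyl C4 on its own face through a six-membered transition state, giving the 2,4-trans (1,3-anti) diol and setting C4 as R, while the hindered C1 ketone is left.

**Step 4**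
Reactants: 5 (2S,4R)-2,4-dihydroxy-2,6,6-trimethylcyclohexan-1-one
Product: 6 (2S,4R)-2,4-bis(tert-butyldimethylsilyloxy)-2,6,6-trimethylcyclohexan-1-one
Conditions: TBSOTf (2.6 equiv), 2,6-lutidine (4 equiv), CH2Cl2, −78 → 0 °C
Reagents that add atoms: tert-butyldimethylsilyl trifluoromethanesulfonate CC(C)(C)[Si](C)(C)OS(=O)(=O)C(F)(F)F
Why: Silyl triflate silylation protects the secondary and the tertiary hydroxyl; the ketone has no α-hydrogen and cannot form a silyl enol ether.

**Step 5**
Reactants: 1 ketoisophorone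
Product: 7 (4S)-4-hydroxy-2,6,6-trimethylcyclohex-2-en-1-one ((S)-phorenol)
Conditions: (R)-2-methyl-CBS-oxazaborolidine (15 mol %), catecholborane (1.3 equiv), toluene, −78 °C
Reagents that add atoms: none
Why: Corey–Bakshi–Shibata reduction: the oxazaborolidine–borane complex binds the unhindered C4 carbonyl with the alkenyl arm as the large group and delivers hydride to one face, setting C4 as S (first stereocentre of this branch), while the C1 carbonyl between two fully substituted carbons does not react.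

**Step 6**
Reactants: 7 (S)-phorenol
Product: 8 (4S)-4-(tert-butyldimethylsilyloxy)-2,6,6-trimethylcyclohex-2-en-1-one
Conditions: TBSCl (1.2 equiv), imidazole (2.5 equiv), DMF, rt
Reagents that add atoms: tert-butyldimethylsilyl chloride CC(C)(C)[Si](C)(C)Cl
Why: Standard silylation of a secondary allylic alcohol; the stereocentre is not touched.

**Step 7**
Reactants: 9 (2E)-3-methylpent-2-en-4-yn-1-ol
Product: 10 [(2E)-3-methylpent-2-en-4-yn-1-yl]triphenylphosphonium bromide
Conditions: Ph3P·HBr (1.05 equiv), MeOH, rt; crystallise the (E)-salt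
Reagents that add atoms: triphenylphosphine hydrobromide Br.c1ccc(cc1)P(c1ccccc1)c1ccccc1
Why: Conversion of an allylic alcohol into its phosphonium salt with Ph3P·HBr (substitution at the primary allylic carbon), the standard entry to carotenoid Wittig salts.

**Step 8**
Reactants: 10 phosphonium bromide (2.3 equiv); 11 (2E,4E,6E)-2,7-dimethylocta-2,4,6-trienedial
Product: 14 (3E,5E,7E,9E,11E,13E,15E)-3,7,12,16-tetramethyloctadeca-3,5,7,9,11,13,15-heptaene-1,17-diyne, via phosphonium ylide 12 (not isolated), via C16 ynal 13 (not isolated)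
Conditions: NaOMe (2.4 equiv), CH2Cl2/MeOH, 0 °C → rt; then reflux in heptane (Z→E), crystallise
Reagents that add atoms: none
Why: Twofold Wittig olefination of the dialdehyde with the semi-stabilised allylic ylide followed by thermal Z→E equilibration of the new disubstituted alkenes, as in C15 + C10 + C15 carotenoid assemblies.

**Step 9**
Reactants: 14 C22 heptaene-diyne (3 equiv); 8 silylated (S)-phorenol
Product: 16 (4S)-4-(tert-butyldimethylsilyloxy)-2,6,6-trimethyl-1-[(3E,5E,7E,9E,11E,13E,15E)-3,7,12,16-tetramethyloctadeca-3,5,7,9,11,13,15-heptaene-1,17-diyn-1-yl]cyclohex-2-en-1-ol (C1 epimers), via lithium acetylide 15 (not isolated)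
Conditions: n-BuLi (1.0 equiv), THF, −78 °C; then 8 (1.0 equiv), −78 → −20 °C; H2O quench; excess 14 recovered
Reagents that add atoms: none
Why: 1,2-Addition of a lithium acetylide to the hindered enone carbonyl (the ring/chain coupling used for abscisic-acid-type compounds); excess diyne keeps the reaction at the mono-adduct, and the new C6 carbinol centre is destroyed later.

**Step 10**
Reactants: 16 mono-adduct; 6 bis-silylated right-ring ketone (1.3 equiv)
Product: 18 bis-propargylic 6,6'-diol (7,8,7',8'-tetradehydro skeleton; 3-OTBS and 4,5-ene in the left ring; 3'-OTBS and 5'-OTBS in the right ring; C6 and C6' epimers), via dilithio species 17 (not isolated)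
Conditions: n-BuLi (2.1 equiv), THF, −78 °C; then 6, −78 → −30 °C; AcOH quench at −78 °C
Reagents that add atoms: none
Why: Acetylide addition to a ketone without α-hydrogen, so enolisation cannot compete and the slim nucleophile can be given time; the cold quench prevents 1,2-silyl migration to the new alkoxide, and the C6' carbinol configuration is irrelevant.

**Step 11**
Reactants: 18 bis-propargylic 6,6'-diol
Product: 19 bis-allylic 6,6'-diol (all-E 7,9,11,13,15,13',11',9',7'-nonaene; C6 and C6' tertiary carbinols; 3-, 3'- and 5'-OTBS)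
Conditions: Red-Al (6 equiv), THF, 0 °C → rt; Rochelle salt work-up
Reagents that add atoms: none
Why: Hydroxyl-directed trans-hydroalumination of propargylic alcohols (Red-Al reduction) gives the (7E) and (7'E) allylic alcohols; the silyl ethers and the polyene are inert.

**Step 12**
Reactants: 19 bis-allylic 6,6'-diol
Product: 20 (3S,3'R,5'S)-3,3',5'-tris-O-TBS-4,5'-retro-β,β-carotene-3,3',5'-triol (all-E)
Conditions: TiCl3 (8 equiv)/LiAlH4 (4 equiv), THF, reflux then 0 °C; slow addition of 19 (high dilution) with Et3N, 0 °C → rt, dark, Ar; chromatography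
Reagents that add atoms: none
Why: Proposed new method: both tertiary carbinols are bound to low-valent titanium, homolysis of the doubly allylic C6–O bond gives a polyenyl radical delocalised from C4 to C7', and loss of the second titanoxy group from C6' (a vinylogous β-scission 22 atoms away) closes the shell as the retro-undecaene, forming both exocyclic C6=C7 and C6'=C7' bonds; the silyl ethers carry no Ti–O bond and stay, and E geometry follows from s-trans conformers with the chain turned toward the gem-dimethyl carbons, away from the 5-methyl and the bulky 5'-OTBS; the closest known reaction type is the Walborsky–Wüst/Solladié titanium-induced 1,4-reductive elimination of 2-ene-1,4-diols to 1,3-dienes.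

**Step 13**
Reactants: 20 tris-TBS ether
Product: 21 target (3S,3'R,5'S,all-E)-4,5'-retro-β,β-carotene-3,3',5'-triol (CNP0269135.1)
Conditions: TBAF (6 equiv), THF, 0 → 40 °C, dark, Ar
Reagents that add atoms: none
Why: Fluoride desilylation under non-acidic conditions, which the acid-labile tertiary polyenylic alcohol tolerates; no stereocentre is touched.

**Compound list**
1 | ketoisophorone (2,6,6-trimethylcyclohex-2-ene-1,4-dione) | CC1=CC(=O)CC(C)(C)C1=O | starting material
2 | (2S,3R)-2,3-epoxy-2,6,6-trimethylcyclohexane-1,4-dione | CC1(C)CC(=O)[C@@H]2O[C@]2(C)C1=O | intermediate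
3 | (2R,3S)-2-hydroxy-2,6,6-trimethyl-3-(phenylselanyl)cyclohexane-1,4-dione | CC1(C)CC(=O)[C@@H]([Se]c2ccccc2)[C@](C)(O)C1=O | intermediate
4 | (2S)-2-hydroxy-2,6,6-trimethylcyclohexane-1,4-dione | O=C1C(C)(C)CC(=O)C[C@]1(C)O | intermediate
5 | (2S,4R)-2,4-dihydroxy-2,6,6-trimethylcyclohexan-1-one | O=C1C(C)(C)C[C@@H](O)C[C@]1(C)O | intermediate
6 | (2S,4R)-2,4-bis(tert-butyldimethylsilyloxy)-2,6,6-trimethylcyclohexan-1-one | O=C1C(C)(C)C[C@@H](O[Si](C)(C)C(C)(C)C)C[C@]1(C)O[Si](C)(C)C(C)(C)C | intermediate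
7 | (4S)-4-hydroxy-2,6,6-trimethylcyclohex-2-en-1-one, (S)-phorenol | CC1=C[C@@H](O)CC(C)(C)C1=O | intermediate
8 | (4S)-4-(tert-butyldimethylsilyloxy)-2,6,6-trimethylcyclohex-2-en-1-one | CC1=C[C@@H](O[Si](C)(C)C(C)(C)C)CC(C)(C)C1=O | intermediate
9 | (2E)-3-methylpent-2-en-4-yn-1-ol | C#C/C(C)=C/CO | starting material
10 | [(2E)-3-methylpent-2-en-4-yn-1-yl]triphenylphosphonium bromide | C#C/C(C)=C/C[P+](c1ccccc1)(c1ccccc1)c1ccccc1.[Br-] | intermediate
11 | (2E,4E,6E)-2,7-dimethylocta-2,4,6-trienedial | O=C/C(C)=C/C=C/C=C(C)/C=O | starting material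
12 | [(2E)-3-methylpent-2-en-4-yn-1-ylidene]triphenylphosphorane | C#C/C(C)=C/C=P(c1ccccc1)(c1ccccc1)c1ccccc1 | intermediate
13 | (2E,4E,6E,8E,10E)-2,7,11-trimethyltrideca-2,4,6,8,10-pentaen-12-ynal | O=C/C(C)=C/C=C/C=C(C)/C=C/C=C(C)/C#C | intermediate
14 | (3E,5E,7E,9E,11E,13E,15E)-3,7,12,16-tetramethyloctadeca-3,5,7,9,11,13,15-heptaene-1,17-diyne | C#C/C(C)=C/C=C/C(C)=C/C=C/C=C(C)/C=C/C=C(C)/C#C | intermediate
15 | mono-lithium acetylide of 14 | [Li]C#C/C(C)=C/C=C/C(C)=C/C=C/C=C(C)/C=C/C=C(C)/C#C | intermediate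
16 | left-ring propargylic alcohol (mono-adduct of 14 with 8; C6 epimers) | CC1=C[C@@H](O[Si](C)(C)C(C)(C)C)CC(C)(C)C1(O)C#C/C(C)=C/C=C/C(C)=C/C=C/C=C(C)/C=C/C=C(C)/C#C | intermediate
17 | O,C-dilithio derivative of 16 (lithium alkoxide and lithium acetylide) | CC1=C[C@@H](O[Si](C)(C)C(C)(C)C)CC(C)(C)C1(O[Li])C#C/C(C)=C/C=C/C(C)=C/C=C/C=C(C)/C=C/C=C(C)/C#C[Li] | intermediate
18 | bis-propargylic 6,6'-diol (C6 and C6' epimers) | CC1=C[C@@H](O[Si](C)(C)C(C)(C)C)CC(C)(C)C1(O)C#C/C(C)=C/C=C/C(C)=C/C=C/C=C(C)/C=C/C=C(C)/C#CC1(O)C(C)(C)C[C@@H](O[Si](C)(C)C(C)(C)C)C[C@]1(C)O[Si](C)(C)C(C)(C)C | intermediate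
19 | bis-allylic 6,6'-diol (all-E nonaene; C6 and C6' epimers) | CC1=C[C@@H](O[Si](C)(C)C(C)(C)C)CC(C)(C)C1(O)/C=C/C(C)=C/C=C/C(C)=C/C=C/C=C(C)/C=C/C=C(C)/C=C/C1(O)C(C)(C)C[C@@H](O[Si](C)(C)C(C)(C)C)C[C@]1(C)O[Si](C)(C)C(C)(C)C | intermediate
20 | 3,3',5'-tris-O-TBS ether of the target | CC1=C[C@@H](O[Si](C)(C)C(C)(C)C)CC(C)(C)\C1=C/C=C(C)/C=C/C=C(C)/C=C/C=C/C(C)=C/C=C/C(C)=C/C=C1\C(C)(C)C[C@@H](O[Si](C)(C)C(C)(C)C)C[C@]1(C)O[Si](C)(C)C(C)(C)C | intermediate
21 | (3S,3'R,5'S,all-E)-4,5'-retro-β,β-carotene-3,3',5'-triol (CNP0269135.1) | CC1=C[C@@H](O)CC(C)(C)\C1=C/C=C(C)/C=C/C=C(C)/C=C/C=C/C(C)=C/C=C/C(C)=C/C=C1\C(C)(C)C[C@@H](O)C[C@]1(C)O | target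

**Step count**
Total: 13 steps. Longest linear sequence: 8 steps (1, 2, 3, 4, 10, 11, 12, 13).

**Three steps most likely to fail**

Step 12 (proposed new 1,22-reductive elimination). Risks are radical dimerisation, over-reduction and E/Z mixtures at C6=C7 and C6'=C7'. The fallback uses only known carbonyl olefinations; it sets out from ketones 8 and 6 and comes back at 20.
- Ketone 8 is treated with (Z)-2-ethoxyvinyllithium to give the left ethoxyvinyl carbinol F7. Dilute acid (allylic transposition with enol-ether hydrolysis) converts it into the left ylidene-acetaldehyde F8. Wittig reaction with 2-(triphenylphosphoranylidene)propanal gives the left C14 retro-enal F9.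
- The same three operations on 6 give the right ethoxyvinyl carbinol F10, the right ylidene-acetaldehyde F11 and the right C14 retro-enal F12.
- The central C12 unit is built from 1,4-dioxane-2,3-diol (glyoxal equivalent) and triethyl 3-methyl-4-phosphonocrotonate by double Horner–Wadsworth–Emmons reaction to the tetraene diester F13. DIBAL-H reduction gives the tetraene diol F14, PBr3 the dibromide F15, and Arbuzov reaction with triethyl phosphite the bisphosphonate F16.
- HWE reaction of excess F16 (NaH, THF) with F9 gives the C26 phosphonate F17. A second HWE reaction of F17 with F12 forms C10'=C11' and gives 20.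

Step 1 (proposed new epoxidation). Risks are low ee from background racemic epoxidation of the electron-poor enedione. The fallback is a known chirality relay; it sets out from 1 and comes back at 2.
- CBS reduction of 1 with the (S)-catalyst gives (R)-phorenol F1, which is silylated to the (R)-silyl ether F2.
- Weitz–Scheffer epoxidation (t-BuOOH, Triton B) anti to the silyloxy group gives the epoxy silyl ether F3.
- Buffered fluoride gives the epoxy alcohol F4, and Dess–Martin oxidation of its C4 carbinol gives 2.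

Step 10 (acetylide addition to the doubly α-quaternary ketone 6). Risks are slow addition and silyl migration. The fallback changes the order of protection and bond formation; it sets out from 5 and comes back at 18.
- TBSCl/imidazole silylates only the secondary hydroxyl of 5 to give the mono-silyl hydroxy ketone F5.
- Its lithium alkoxide (smaller, chelation-activated carbonyl) is added to 17 to give the 5'-hydroxy adduct F6.
- Site-selective silylation of the least hindered tertiary hydroxyl (5'-OH) with TBSOTf/2,6-lutidine at −78 °C gives 18.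

**Further compounds**
F1 | step 1 | (4R)-4-hydroxy-2,6,6-trimethylcyclohex-2-en-1-one, (R)-phorenol | CC1=C[C@H](O)CC(C)(C)C1=O
F2 | step 1 | (4R)-4-(tert-butyldimethylsilyloxy)-2,6,6-trimethylcyclohex-2-en-1-one | CC1=C[C@H](O[Si](C)(C)C(C)(C)C)CC(C)(C)C1=O
F3 | step 1 | (2S,3S,4R)-4-(tert-butyldimethylsilyloxy)-2,3-epoxy-2,6,6-trimethylcyclohexan-1-one | CC1(C)C[C@@H](O[Si](C)(C)C(C)(C)C)[C@@H]2O[C@]2(C)C1=O
F4 | step 1 | (2S,3S,4R)-2,3-epoxy-4-hydroxy-2,6,6-trimethylcyclohexan-1-one | CC1(C)C[C@@H](O)[C@@H]2O[C@]2(C)C1=O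
F5 | step 10 | (2S,4R)-4-(tert-butyldimethylsilyloxy)-2-hydroxy-2,6,6-trimethylcyclohexan-1-one | O=C1C(C)(C)C[C@@H](O[Si](C)(C)C(C)(C)C)C[C@]1(C)O
F6 | step 10 | 5'-hydroxy analogue of 18 (bis-propargylic 5',6,6'-triol) | CC1=C[C@@H](O[Si](C)(C)C(C)(C)C)CC(C)(C)C1(O)C#C/C(C)=C/C=C/C(C)=C/C=C/C=C(C)/C=C/C=C(C)/C#CC1(O)C(C)(C)C[C@@H](O[Si](C)(C)C(C)(C)C)C[C@]1(C)O
F7 | step 12 | (4S)-4-(tert-butyldimethylsilyloxy)-1-[(Z)-2-ethoxyethenyl]-2,6,6-trimethylcyclohex-2-en-1-ol | CC1=C[C@@H](O[Si](C)(C)C(C)(C)C)CC(C)(C)C1(O)/C=C\OCC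
F8 | step 12 | (2E)-2-[(4S)-4-(tert-butyldimethylsilyloxy)-2,6,6-trimethylcyclohex-2-en-1-ylidene]acetaldehyde | CC1=C[C@@H](O[Si](C)(C)C(C)(C)C)CC(C)(C)\C1=C/C=O
F9 | step 12 | (2E,4E)-4-[(4S)-4-(tert-butyldimethylsilyloxy)-2,6,6-trimethylcyclohex-2-en-1-ylidene]-2-methylbut-2-enal | CC1=C[C@@H](O[Si](C)(C)C(C)(C)C)CC(C)(C)\C1=C/C=C(C)/C=O
F10 | step 12 | (2S,4R)-2,4-bis(tert-butyldimethylsilyloxy)-1-[(Z)-2-ethoxyethenyl]-2,6,6-trimethylcyclohexan-1-ol | CCO\C=C/C1(O)C(C)(C)C[C@@H](O[Si](C)(C)C(C)(C)C)C[C@]1(C)O[Si](C)(C)C(C)(C)C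
F11 | step 12 | (2E)-2-[(2S,4R)-2,4-bis(tert-butyldimethylsilyloxy)-2,6,6-trimethylcyclohexylidene]acetaldehyde | O=C/C=C1\C(C)(C)C[C@@H](O[Si](C)(C)C(C)(C)C)C[C@]1(C)O[Si](C)(C)C(C)(C)C
F12 | step 12 | (2E,4E)-4-[(2S,4R)-2,4-bis(tert-butyldimethylsilyloxy)-2,6,6-trimethylcyclohexylidene]-2-methylbut-2-enal | O=C/C(C)=C/C=C1\C(C)(C)C[C@@H](O[Si](C)(C)C(C)(C)C)C[C@]1(C)O[Si](C)(C)C(C)(C)C
F13 | step 12 | diethyl (2E,4E,6E,8E)-3,8-dimethyldeca-2,4,6,8-tetraenedioate | CCOC(=O)/C=C(C)/C=C/C=C/C(C)=C/C(=O)OCC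
F14 | step 12 | (2E,4E,6E,8E)-3,8-dimethyldeca-2,4,6,8-tetraene-1,10-diol | OC/C=C(C)/C=C/C=C/C(C)=C/CO
F15 | step 12 | (2E,4E,6E,8E)-1,10-dibromo-3,8-dimethyldeca-2,4,6,8-tetraene | BrC/C=C(C)/C=C/C=C/C(C)=C/CBr
F16 | step 12 | tetraethyl [(2E,4E,6E,8E)-3,8-dimethyldeca-2,4,6,8-tetraene-1,10-diyl]bis(phosphonate) | CCOP(=O)(OCC)C/C=C(C)/C=C/C=C/C(C)=C/CP(=O)(OCC)OCC
F17 | step 12 | C26 retro-polyenyl phosphonate (left ring through C11', diethyl phosphonate at C11') | CC1=C[C@@H](O[Si](C)(C)C(C)(C)C)CC(C)(C)\C1=C/C=C(C)/C=C/C=C(C)/C=C/C=C/C(C)=C/CP(=O)(OCC)OCC
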